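The trap in this pair is to set 3.0 M of free monomer in cedar against 0.80 M in larch and expect longer chains from the richer charge. But the loading stands on the free monomer, so cedar also carries 8.40 mM of pre-initiator against 2.24 mM in larch.

| flask | free monomer | pre-initiator | remark | time |
|---|---|---|---|---|
| Thursday's | 0.80 M | 0.42 mol% | run made earlier |  |
| Tuesday's | 0.80 M | 0.14 mol% | run made earlier |  |
| larch | 0.80 M | 0.28 mol% |  | 1.0 h |
| cedar | 3.0 M | 0.28 mol% |  | 1.0 h |

- Thursday's (time / min: monomer in chains / %): 0.667: 1.4; 2.00: 7.0; 3.00: 12.8; 5.00: 24.5; 8.00: 40.9; 10.0: 48.6; 12.0: 54.9
- Tuesday's (time / min: monomer in chains / %): 0.667: 0.6; 2.00: 2.0; 3.00: 4.0; 5.00: 9.0; 8.00: 18.1; 10.0: 22.7; 12.0: 27.8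

(scatter of a reading: 0.5 percentage points)

- the average divides the monomer in chains by the number of chains begun, living and dead together
- the earlier runs were read with a standard deviation of 0.5 percentage points
- the earlier runs do not show the number of chains; that part of a forecast is a guess

- which of the two ends with the longer chains by the average number of monomer units in a chain (chains begun, living or dead) ("neither" if they lie within 10%) (larch / cedar / neither)
- average number of monomer units in a chain (chains begun, living or dead) at the end, larch
- average number of monomer units in a chain (chains begun, living or dead) at the end, cedar

I therefore reckon with the ceiling length, the units of free monomer charged per pre-initiator, 357, the same in both flasks. If each pre-initiator begins one chain, which the readings cannot show, the average (the number-average degree of polymerisation) is the ceiling length times one minus the fraction of free monomer left.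

Turned round, larch wins if cedar keeps the larger fraction left, and even a cedar that used its whole charge ties if larch leaves under 9.09%. Thursday's run still has 45.1% left at 12.0 min. Over its last readings the logarithm of the fraction left falls at 0.0676 /min, faster than the 0.0315 /min read from Tuesday's run. Larch's loading is the mean of those two, so I read its slope as their mean, 0.0496 /min, and its logarithm at 12.0 min as the mean of theirs, 0.561; held to 1.0 h, that slope leaves 5.29%, under that limit, which reads as neither. Larch stays above the limit if its slope averages below 0.0383 /min, and Thursday's slope has already sagged from 0.0816 /min over the readings before, so I commit to cedar, narrowly, expecting its 3.75 times larch's pre-initiator per litre to leave it the smaller fraction.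

The forecast also says cedar, with 285 for larch and 342 for cedar, taking as a guess that “nearly all pre-initiator has begun chains by 1 h in both”.

The flasks give cedar, with 257 for larch and 331 for cedar.

    free monomer + initiator → living end + monomer in chains (k = 0.232 /M/s)
    monomer in chains + living end → free monomer + living end, rate k2*[living end] as long as [monomer in chains] is above zero (k = 0.171 /s)
    pre-initiator ⇌ initiator (K = 1.10, k = 0.00662 /s)
    free monomer + living end → monomer in chains + living end, rate k4*[living end]*[free monomer] (k = 0.768 /M/s)

Both flasks have come to rest at a floor of free monomer, c(free monomer) being 0.224 M in larch and 0.223 M in cedar, the ratio of the back to the forward constant being 0.223 M. The ceiling length times the used fraction gives 257 for larch and 331 for cedar. For the neighbour like cedar at 0.75 M, which leaves 30%, it gives 250, and that flask stands at 250. Ten times the time, 10.0 h, still leaves free monomer at 27.8% in larch and 7.42% in cedar, with averages of 258 and 331.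

The readings were computed on assumed constants; noise was put on by code.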